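The constants used here are invented; the result is computed.

- Turn the question round before reckoning anything: ask what would have to be true of the given numbers for oak, the hotter flask, to beat maple on the share of target.

- maple: substrate 1.0 M; free catalyst 1.8 mM; temperature 45 °C; time 40 s
- oak: substrate 1.0 M; free catalyst 1.8 mM; temperature 70 °C; time 40 s

    substrate ⇌ target (K1 = 2.3, k1 = 0.034 s⁻¹, Ea1 = 79.0 kJ mol⁻¹, ΔH1 = −39.0 kJ mol⁻¹)
    substrate ⇌ isomer of the product A (K2 = 1.2, k2 = 0.0073 s⁻¹, Ea2 = 84.0 kJ mol⁻¹, ΔH2 = −14.0 kJ mol⁻¹)
    substrate + free catalyst ⇌ isomer of the product B + free catalyst, rate k3*[substrate]*[free catalyst] forward; the back reaction follows from the equilibrium constant (K3 = 0.69, k3 = 3.2 M⁻¹ s⁻¹, Ea3 = 52.0 kJ mol⁻¹, ΔH3 = 12.0 kJ mol⁻¹)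
    target → over-reaction product (k4 = 0.0094 s⁻¹, Ea4 = 97.0 kJ mol⁻¹)
    free catalyst → spent catalyst (k5 = 0.0067 s⁻¹, Ea5 = 103 kJ mol⁻¹)
    free catalyst + target ⇌ idle complex, settled at all times (K6 = 1.4 M⁻¹, ΔH6 = −8.00 kJ mol⁻¹)
    (constants at 70 °C)

- what is said of target includes idle complex
- the constants hold at 70 °C; other temperatures follow from the activation energies and enthalpies

- the best flask by share of target in all that became target or isomer of the product A or isomer of the product B or over-reaction product; "all alike" if 1.5 percentage points covers them all (maple / oak / all alike)
- share of target in all that became target or isomer of the product A or isomer of the product B or over-reaction product, maple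
- share of target in all that became target or isomer of the product A or isomer of the product B or over-reaction product, oak

- At the start of a flask the substrate splits by its forward rates, so I call the race share (kinetic control) the forward rate to target over the sum of the forward rates of the three isomerising steps; for oak, even with the whole catalyst charge free, it is 72.2%.

- For maple I slow the step to target by 8.8 to 0.00386 s⁻¹, and I take the fast balance with idle complex as settled at mid-run, where target stands near 0.0772 M, which leaves 88.1% of the catalyst free, so the forward rates sum to 0.00579 s⁻¹ and the race share of maple is 66.6%.

- Oak therefore leads the race, and the turned question becomes this: does oak keep that lead until it is read?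

- The quantity I carry is 14.2 s for oak, the relaxation half-life of the step from substrate to target, the time that step by itself, running both ways, needs to halve the gap to its balance; for maple it is 156 s.

- The reading at 40 s comes 2.82 half-lives into oak but 0.256 into maple, so I keep maple at its race share, while in oak target is made early enough to stand and drain, and I charge oak for that: taking target as made on average at mid-run, it has stood for half of the reading time, so a fraction 82.9% of it escapes over-reaction and the share of oak comes to 59.9%.

- I do not move oak to a balance of its three steps, since isomer of the product A relaxes in 51.8 s, longer than the reading time; the oak figure stays a rough commitment, and I name maple.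

- The forecast names maple too, with 66% (64% to 68%) for maple and 55.5% (53% to 58%) for oak, on the ground that in the hotter flask “the reverse reaction and over-reaction drain target”.

- The flasks give 66.1% for maple and 56.1% for oak, so maple leads by 10 percentage points, although oak, with the smaller share, has converted 72.2% of its substrate against 20.3% in maple and holds more target, 40.5% of its charge against 13.4%. The same oak read at 15 s, which is 1.06 half-lives in, shows a share of 67.3%.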